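**Retrosynthetic overview**

1. Numbering used throughout: C1 = CH–O‑angelate, C2 = ring CH2, C3 = CH–OH, C4 = methyl‑bearing quaternary cyclobutane carbon, C5 and C7 = cyclobutane CH bridgeheads, C6 = cyclobutane CH that carries C11 [C(CH3)(CH2OAc)], C8 = ring C=O, C9 = CH2, C10 = CH–CH3. The cyclobutane is C4–C5–C6–C7, the cyclohexanone is C5–C6(or C4)–C7–C8–C9–C10, and the seven‑membered ring is C1–C2–C3–C4–C5(or C7)–C6–C11.
2. Feature: C4 is a quaternary cyclobutane carbon whose bond to C3 lies 1,3‑cis across the four‑membered ring to the C6–C11 bond, on the face opposite the C8–C9–C10 bridge. A C4=CH2 group can therefore become the methyl while its tertiary radical is caught at C3 by a C1(=O)–C2=C3–OPMB arm hung from C11.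
3. Last ring (seven‑membered): C3–C4 by iron‑hydride HAT and 7‑endo radical conjugate addition (25 → 28). A C3–OH‑directed Evans–Tishchenko reduction then sets C1, followed by angeloylation, acetylation and release of C3–OH.
4. Second ring (cyclohexanone): C7–C8 by intramolecular Mukaiyama aldol of cyclobutanone silyl enol ether 17. The cyclobutanone C4=O is then methylenated and the C11 arm is raised to the alkoxy enone; C8 is carried as a free ketone.
5. First ring (cyclobutane): auxiliary‑controlled keteniminium [2+2] of glutaramide 11 (C10 from the 3‑methylglutarate half‑ester) with alkene 7, whose quaternary C11 comes from Sharpless epoxidation and epoxy silyl ether rearrangement.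

Key step: step 18

Assumption: the (2R,5R)‑pyrrolidine keteniminium is taken to add the alkene in the endo sense and on the face that gives cis adduct 13 with the C6 configuration drawn; if the facial sense is the opposite, the (2S,5S)‑amine is used in the same way.

---

**Step 1**
Reactants: 1 (E)-3-methylpent-2-en-4-yn-1-ol
Product: 2 (E)-3-methylpenta-2,4-dien-1-ol
Conditions: H2 (1 atm), Pd/CaCO3 poisoned with Pb(OAc)2, quinoline, EtOAc, rt
Reagents that add atoms: none
Why: Lindlar semi‑hydrogenation should reduce only the terminal alkyne to the vinyl group and leave the (E)‑trisubstituted alkene untouched.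

**Step 2**
Reactants: 2 (E)-3-methylpenta-2,4-dien-1-ol
Product: 3 [(2S,3S)-3-ethenyl-3-methyloxiran-2-yl]methanol
Conditions: Ti(OiPr)4 (10 mol %), L-(+)-diethyl tartrate (12 mol %), t-BuOOH, 4 Å MS, CH2Cl2, −20 °C
Reagents that add atoms: tert-butyl hydroperoxide CC(C)(C)OO
Why: Sharpless asymmetric epoxidation is directed by the allylic hydroxyl to the C2=C3 alkene only, and L‑(+)‑tartrate should give the (2S,3S)‑epoxide as it does with geraniol.

**Step 3**
Reactants: 3 [(2S,3S)-3-ethenyl-3-methyloxiran-2-yl]methanol
Product: 4 tert-butyl{[(2S,3S)-3-ethenyl-3-methyloxiran-2-yl]methoxy}diphenylsilane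
Conditions: TBDPSCl, imidazole, DMF, 0 °C to rt
Reagents that add atoms: tert-butyl(chloro)diphenylsilane CC(C)(C)[Si](Cl)(c1ccccc1)c1ccccc1
Why: Routine silylation installs the robust silyl ether that serves as the migrating silyloxymethyl group and later as the protected acetoxymethyl arm of C11.

**Step 4**
Reactants: 4 epoxy silyl ether
Product: 5 (2S)-2-{[tert-butyl(diphenyl)silyl]oxymethyl}-2-methylbut-3-enal
Conditions: MeAl(OAr)2 (Ar = 4-bromo-2,6-di-tert-butylphenyl; from Me3Al and 2 ArOH), CH2Cl2, −78 to −40 °C
Reagents that add atoms: none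
Why: In the Yamamoto–Maruoka epoxy silyl ether rearrangement the bulky aluminium Lewis acid opens the epoxide at the allylic tertiary carbon and the silyloxymethyl group shifts anti to the leaving oxygen, so the epoxide chirality is transferred with inversion and sets quaternary C11.

**Step 5**
Reactants: 5 α‑quaternary aldehyde
Product: 6 (2R)-2-{[tert-butyl(diphenyl)silyl]oxymethyl}-2-methylbut-3-en-1-ol
Conditions: NaBH4, MeOH, −20 °C, short reaction time
Reagents that add atoms: none
Why: Hydride reduction of the non‑epimerisable aldehyde is run cold and briefly so that 1,5‑silyl migration, which would scramble C11, should not compete.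

**Step 6**
Reactants: 6 primary alcohol
Product: 7 (2R)-1-[tert-butyl(dimethyl)silyl]oxy-2-{[tert-butyl(diphenyl)silyl]oxymethyl}-2-methylbut-3-ene
Conditions: TBSCl, imidazole, CH2Cl2, 0 °C to rt
Reagents that add atoms: tert-butyl(chloro)dimethylsilane CC(C)(C)[Si](C)(C)Cl
Why: Silylation gives two primary silyl ethers of different lability, so the TBS arm (future C1) can later be freed in the presence of the TBDPS arm.

**Step 7**
Reactants: 8 methyl hydrogen (S)-3-methylglutarate; 9 (2R,5R)-2,5-dimethylpyrrolidine
Product: 11 methyl (3S)-5-[(2R,5R)-2,5-dimethylpyrrolidin-1-yl]-3-methyl-5-oxopentanoate, via acid chloride 10 (not isolated)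
Conditions: (COCl)2, cat. DMF, CH2Cl2, 0 °C to rt; then 9, Et3N, CH2Cl2, 0 °C
Reagents that add atoms: none
Why: Acylation of the hindered secondary amine through the acid chloride leaves the C10 stereocentre (β to both carbonyls) untouched; the free‑acid end of the (S)‑half‑ester must become the amide for the C10 methyl to have the configuration of the target.

**Step 8**
Reactants: 11 glutaramide; 7 alkene
Product: 15 trans‑cyclobutanone keto ester (C4 ketone; C5 chain trans to the C6 substituent), via keteniminium triflate 12 (not isolated), via cyclobutaniminium triflate 13 (not isolated), via cis-cyclobutanone 14 (not isolated)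
Conditions: Tf2O, 2,4,6-collidine, ClCH2CH2Cl, −20 to 80 °C; aq. NaHCO3, 60 °C; then DBU, CH2Cl2, rt
Reagents that add atoms: water O
Why: In this Ghosez keteniminium–alkene [2+2] the iminium carbon (C4) bonds to the terminal CH2 (C7) and the α‑carbon (C5) to the substituted alkene carbon (C6); the C2‑symmetric pyrrolidine shields one face for C5–C6 bond formation so that the non‑epimerisable C6 is set by the auxiliary, and after hydrolysis DBU epimerises the enolisable C5 to the more stable trans ketone.

**Step 9**
Reactants: 15 trans‑cyclobutanone keto ester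
Product: 16 tert‑butyldimethylsilyl enol ether of the cyclobutanone (C4=C7 double bond, ester intact)
Conditions: LDA (1.1 equiv), THF, −78 °C; TBSCl, DMPU, −78 to −20 °C
Reagents that add atoms: tert-butyl(chloro)dimethylsilane CC(C)(C)[Si](C)(C)Cl
Why: Kinetic deprotonation should take the accessible C7–H (the C5–H is tertiary and cis to the bulky C6 substituent) and the ketone is far more acidic than the ester, so O‑silylation gives the C4=C7 enol ether regioselectively.

**Step 10**
Reactants: 16 silyl enol ether ester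
Product: 17 silyl enol ether aldehyde (C8 = CHO)
Conditions: i-Bu2AlH (1.1 equiv), CH2Cl2, −78 °C; Rochelle salt work‑up
Reagents that add atoms: none
Why: Low‑temperature DIBAL reduction stops at the aldehyde through the stable tetrahedral aluminium hemiacetal, and silyl enol ethers and silyl ethers are inert to the reagent.

**Step 11**
Reactants: 17 silyl enol ether aldehyde
Product: 18 8-hydroxy bicyclo[3.1.1]heptan-6-one (systematically 2-hydroxy-4-methyl-7-substituted bicyclo[3.1.1]heptan-6-one; both C8 epimers)
Conditions: BF3·OEt2, CH2Cl2, −78 °C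
Reagents that add atoms: none
Why: The intramolecular Mukaiyama aldol forms C7–C8 irreversibly, since loss of the silyl group as the fluoride prevents reversal despite the added ring strain; the tether from C5 forces attack on the face of C7 cis to the C5 chain, which fixes C7, while the C8 carbinol configuration is irrelevant.

**Step 12**
Reactants: 18 hydroxy cyclobutanone
Product: 19 6-methylidene bicyclic alcohol (C4=CH2, C8–OH)
Conditions: Zn, CH2Br2, TiCl4, THF/CH2Cl2, 0 °C to rt (Takai–Lombardo)
Reagents that add atoms: dibromomethane BrCBr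
Why: The non‑basic zinc/titanium methylene reagent olefinates the strained, non‑enolisable cyclobutanone without triggering retro‑aldol of the β‑hydroxy ketone, which a Wittig ylide might cause.

**Step 13**
Reactants: 19 methylidene bis‑silyl ether
Product: 20 diol (C8–OH and the primary CH2OH of the C1 arm; TBDPS ether kept)
Conditions: HF·pyridine, pyridine, THF, 0 °C
Reagents that add atoms: none
Why: Buffered fluoride cleaves the primary TBS ether much faster than the TBDPS ether and leaves the acid‑sensitive methylenecyclobutane alone.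

**Step 14**
Reactants: 20 diol
Product: 21 hydroxy aldehyde (C1 = CHO on quaternary C11; C8–OH free)
Conditions: TEMPO (10 mol %), PhI(OAc)2, CH2Cl2, rt
Reagents that add atoms: none
Why: Oxoammonium oxidation is selective for the primary alcohol over the hindered secondary C8 alcohol, and the α‑quaternary aldehyde cannot epimerise.

**Step 15**
Reactants: 21 hydroxy aldehyde
Product: 22 propargylic alcohol diol (C1 carbinol and C8 carbinol as epimer mixtures)
Conditions: HC≡CMgBr (3 equiv), THF, −78 to 0 °C
Reagents that add atoms: ethynylmagnesium bromide C#C[Mg]Br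
Why: Grignard addition to the aldehyde is chemoselective by design because C8 is still at the alcohol oxidation level, and both new or unresolved carbinol centres are removed in the next step.

**Step 16**
Reactants: 22 propargylic alcohol diol
Product: 23 ynone diketone (C1 ynone, C8 ketone)
Conditions: Dess–Martin periodinane (3 equiv), NaHCO3, CH2Cl2, 0 °C to rt
Reagents that add atoms: none
Why: Dess–Martin oxidation converts both secondary alcohols under neutral conditions and converges the epimer mixtures; the C8 ketone cannot conjugate with the exocyclic alkene because C7 is a bridgehead.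

**Step 17**
Reactants: 23 ynone diketone; 24 4-methoxybenzyl alcohol
Product: 25 bicyclic methylenecyclobutane with the (E)-β-(4-methoxybenzyloxy) enone arm (C8 ketone free)
Conditions: PMe3 (10 mol %), CH2Cl2, 0 °C to rt
Reagents that add atoms: none
Why: Phosphine‑catalysed conjugate addition of an alcohol to a terminal ynone gives the thermodynamically preferred (E)-β-alkoxy enone, and the unconjugated C8 ketone is a spectator.

**Step 18**
Reactants: 25 methylenecyclobutane alkoxy enone
Product: 28 tricyclic seven‑ring ketone with the PMB ether on C3 and the new C4 methyl, via tertiary cyclobutyl radical 26 (not isolated), via α-keto radical 27 (not isolated)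
Conditions: Fe(acac)3 (30 mol %), PhSiH3 (2.5 equiv, slow addition), EtOH/(CH2OH)2 5:1, 0.01 M, 60 °C
Reagents that add atoms: none
Why: An iron hydride formed from Fe(acac)3 and PhSiH3 transfers a hydrogen atom to the CH2 terminus of the 1,1‑disubstituted alkene, which makes the C4 methyl and tertiary radical 26; 26 adds to C3, the β‑carbon of the vinylogous ester, and α‑keto radical 27 is reduced by divalent iron and protonated by ethanol, the closest known reaction type being the iron‑hydride reductive olefin coupling (radical conjugate addition) used to build quaternary carbons. The seven‑membered ring closes in the 7‑endo mode, because 6‑exo attack at C2 is polarity‑mismatched for the nucleophilic tertiary radical. The C4 configuration is fixed by the tether: the enone hangs from C6 on the face away from the C8–C9–C10 bridge, so C3 can only bond to that face and the methyl is forced to the bridge side. The C3 configuration is the least certain element: the forming ring should lean towards C7 so that the bulky silyloxymethyl group on C11 stays pseudo‑equatorial, and with the (E)‑enol ether the alkoxy group then points outwards, which is the required configuration. The step needs hydrogen‑atom transfer to the electron‑rich methylene rather than the push–pull enone and cyclisation faster than reduction of 26, which the donor character of the exocyclic alkene, high dilution and slow silane addition should secure. The protic medium should protonate the iron enolate before it can expel the alkoxide.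

**Step 19**
Reactants: 28 tricyclic PMB ether
Product: 29 tricyclic β-hydroxy ketone (C3–OH, C1 ketone, C8 ketone, TBDPS ether)
Conditions: DDQ, CH2Cl2/pH 7 buffer, 0 °C
Reagents that add atoms: none
Why: Oxidative cleavage of the PMB ether under buffered conditions frees C3–OH without dehydrating the β‑hydroxy ketone.

**Step 20**
Reactants: 29 β-hydroxy ketone
Product: 30 C3 pent-4-enoate C1 alcohol (1,3‑anti)
Conditions: CH2=CHCH2CH2CHO (6 equiv), SmI2 (30 mol %), THF, −10 °C
Reagents that add atoms: pent-4-enal C=CCCC=O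
Why: In the Evans–Tishchenko reduction the samarium‑bound hemiacetal on the C3 oxygen delivers hydride to C1 through a six‑membered transition state, necessarily on the ring face cis to C3–O, so C1–OH is formed anti to C3–O as in the target, C3 leaves as a selectively removable ester, and the C8 ketone, which has no β‑hydroxyl, is untouched.

**Step 21**
Reactants: 30 C1 alcohol; 31 angelic acid [(Z)-2-methylbut-2-enoic acid]
Product: 33 C1 angelate C3 pent-4-enoate, via mixed anhydride 32 (not isolated)
Conditions: 31, 2,4,6-trichlorobenzoyl chloride, Et3N, toluene, rt; then 30, toluene, 80 °C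
Reagents that add atoms: none
Why: Yamaguchi‑type mixed‑anhydride acylation without DMAP is the established way to esterify hindered alcohols with angelic acid without Z‑to‑E isomerisation, and C1–OH is the only free hydroxyl.

**Step 22**
Reactants: 33 angelate silyl ether
Product: 34 primary alcohol (CH2OH on C11)
Conditions: HF·pyridine, THF, 0 °C to rt
Reagents that add atoms: none
Why: Acidic fluoride removes the TBDPS group while avoiding the base‑induced 1,3‑acyl migration of the neighbouring angelate that TBAF could cause.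

**Step 23**
Reactants: 34 primary alcohol
Product: 35 acetate (CH2OAc on C11)
Conditions: AcCl, 2,4,6-collidine, CH2Cl2, −78 °C
Reagents that add atoms: acetyl chloride CC(Cl)=O
Why: Low‑temperature acetylation of the only free hydroxyl should be complete before any acyl migration.

**Step 24**
Reactants: 35 acetate angelate pent-4-enoate
Product: 36 target (CNP0212099.1)
Conditions: I2, NaHCO3, THF/H2O, rt
Reagents that add atoms: none
Why: Iodolactonisation of the pent‑4‑enoate (iodonium formation, 5‑exo attack by the ester carbonyl, hydrolysis) releases C3–OH under neutral conditions to which the acetate and the electron‑poor angelate alkene should be inert.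

---

**Compound list**

1 | (E)-3-methylpent-2-en-4-yn-1-ol | C#C/C(C)=C/CO | starting material
2 | (E)-3-methylpenta-2,4-dien-1-ol | C=C/C(C)=C/CO | intermediate
3 | [(2S,3S)-3-ethenyl-3-methyloxiran-2-yl]methanol | OC[C@@H]1O[C@@]1(C)C=C | intermediate
4 | tert-butyl{[(2S,3S)-3-ethenyl-3-methyloxiran-2-yl]methoxy}diphenylsilane | CC(C)(C)[Si](c1ccccc1)(c1ccccc1)OC[C@@H]1O[C@@]1(C)C=C | intermediate
5 | (2S)-2-{[tert-butyl(diphenyl)silyl]oxymethyl}-2-methylbut-3-enal | C=C[C@@](C)(CO[Si](c1ccccc1)(c1ccccc1)C(C)(C)C)C=O | intermediate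
6 | (2R)-2-{[tert-butyl(diphenyl)silyl]oxymethyl}-2-methylbut-3-en-1-ol | C=C[C@@](C)(CO[Si](c1ccccc1)(c1ccccc1)C(C)(C)C)CO | intermediate
7 | (2R)-1-[tert-butyl(dimethyl)silyl]oxy-2-{[tert-butyl(diphenyl)silyl]oxymethyl}-2-methylbut-3-ene | C=C[C@@](C)(CO[Si](c1ccccc1)(c1ccccc1)C(C)(C)C)CO[Si](C)(C)C(C)(C)C | intermediate
8 | methyl hydrogen (S)-3-methylglutarate | COC(=O)C[C@@H](C)CC(=O)O | starting material
9 | (2R,5R)-2,5-dimethylpyrrolidine | C[C@@H]1CC[C@@H](C)N1 | starting material
10 | methyl (3R)-5-chloro-3-methyl-5-oxopentanoate (acid chloride of 8, same spatial arrangement) | COC(=O)C[C@@H](C)CC(=O)Cl | intermediate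
11 | methyl (3S)-5-[(2R,5R)-2,5-dimethylpyrrolidin-1-yl]-3-methyl-5-oxopentanoate | COC(=O)C[C@@H](C)CC(=O)N1[C@H](C)CC[C@H]1C | intermediate
12 | keteniminium triflate from 11 (N-alkenylidene-2,5-dimethylpyrrolidinium) | COC(=O)C[C@@H](C)C=C=[N+]1[C@H](C)CC[C@H]1C.[O-]S(=O)(=O)C(F)(F)F | intermediate
13 | cyclobutaniminium triflate, C5 chain cis to the C6 substituent | COC(=O)C[C@@H](C)[C@H]1C(=[N+]2[C@H](C)CC[C@H]2C)C[C@H]1[C@@](C)(CO[Si](c3ccccc3)(c3ccccc3)C(C)(C)C)CO[Si](C)(C)C(C)(C)C.[O-]S(=O)(=O)C(F)(F)F | intermediate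
14 | cis-2,3-disubstituted cyclobutanone (C5 epimer of 15) | COC(=O)C[C@@H](C)[C@H]1C(=O)C[C@H]1[C@@](C)(CO[Si](c2ccccc2)(c2ccccc2)C(C)(C)C)CO[Si](C)(C)C(C)(C)C | intermediate
15 | trans-2,3-disubstituted cyclobutanone: methyl (3R)-3-(2-oxocyclobutyl)butanoate carrying at C6 the C(CH3)(CH2OTBDPS)(CH2OTBS) group | COC(=O)C[C@@H](C)[C@@H]1C(=O)C[C@H]1[C@@](C)(CO[Si](c2ccccc2)(c2ccccc2)C(C)(C)C)CO[Si](C)(C)C(C)(C)C | intermediate
16 | TBS enol ether of 15 (C4=C7) | COC(=O)C[C@@H](C)[C@@H]1C(O[Si](C)(C)C(C)(C)C)=C[C@H]1[C@@](C)(CO[Si](c2ccccc2)(c2ccccc2)C(C)(C)C)CO[Si](C)(C)C(C)(C)C | intermediate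
17 | enol ether aldehyde (C8 = CHO) | O=CC[C@@H](C)[C@@H]1C(O[Si](C)(C)C(C)(C)C)=C[C@H]1[C@@](C)(CO[Si](c2ccccc2)(c2ccccc2)C(C)(C)C)CO[Si](C)(C)C(C)(C)C | intermediate
18 | 2-hydroxy-4-methyl-7-[C(CH3)(CH2OTBDPS)(CH2OTBS)]bicyclo[3.1.1]heptan-6-one (C8–OH, both epimers) | O=C2[C@@H]3[C@@H]([C@H]2C(O)C[C@H]3C)[C@@](C)(CO[Si](c5ccccc5)(c5ccccc5)C(C)(C)C)CO[Si](C)(C)C(C)(C)C | intermediate
19 | 6-methylidene analogue of 18 (C4=CH2, C8–OH) | C=C2[C@@H]3[C@@H]([C@H]2C(O)C[C@H]3C)[C@@](C)(CO[Si](c5ccccc5)(c5ccccc5)C(C)(C)C)CO[Si](C)(C)C(C)(C)C | intermediate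
20 | diol (C8–OH, CH2OH arm, TBDPS ether) | C=C2[C@@H]3[C@@H]([C@H]2C(O)C[C@H]3C)[C@@](C)(CO[Si](c5ccccc5)(c5ccccc5)C(C)(C)C)CO | intermediate
21 | hydroxy aldehyde (C1 = CHO) | C=C2[C@@H]3[C@@H]([C@H]2C(O)C[C@H]3C)[C@@](C)(CO[Si](c5ccccc5)(c5ccccc5)C(C)(C)C)C=O | intermediate
22 | propargylic alcohol diol (C1 and C8 carbinols as mixtures) | C=C2[C@@H]3[C@@H]([C@H]2C(O)C[C@H]3C)[C@@](C)(CO[Si](c5ccccc5)(c5ccccc5)C(C)(C)C)C(O)C#C | intermediate
23 | ynone diketone (4-methyl-6-methylidenebicyclo[3.1.1]heptan-2-one with the C11 ynone arm) | C=C2[C@@H]3[C@@H]([C@H]2C(=O)C[C@H]3C)[C@@](C)(CO[Si](c5ccccc5)(c5ccccc5)C(C)(C)C)C(=O)C#C | intermediate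
24 | 4-methoxybenzyl alcohol | COc1ccc(CO)cc1 | starting material
25 | key‑step precursor: methylenecyclobutane ketone with the (E)-β-(4-methoxybenzyloxy) enone arm | C=C2[C@@H]3[C@@H]([C@H]2C(=O)C[C@H]3C)[C@@](C)(CO[Si](c5ccccc5)(c5ccccc5)C(C)(C)C)C(=O)/C=C/OCc6ccc(OC)cc6 | intermediate
26 | tertiary cyclobutyl radical at C4 (methyl formed) | C[C]2[C@@H]3[C@@H]([C@H]2C(=O)C[C@H]3C)[C@@](C)(CO[Si](c5ccccc5)(c5ccccc5)C(C)(C)C)C(=O)/C=C/OCc6ccc(OC)cc6 | intermediate
27 | α-keto radical at C2 after ring closure | O=C1[CH][C@@H](OCc6ccc(OC)cc6)[C@]2(C)[C@@H]3[C@@H]([C@H]2C(=O)C[C@H]3C)[C@@]1(C)CO[Si](c5ccccc5)(c5ccccc5)C(C)(C)C | intermediate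
28 | key‑step product: tricyclic diketone, C3–OPMB, C4 methyl, CH2OTBDPS | O=C1C[C@@H](OCc6ccc(OC)cc6)[C@]2(C)[C@@H]3[C@@H]([C@H]2C(=O)C[C@H]3C)[C@@]1(C)CO[Si](c5ccccc5)(c5ccccc5)C(C)(C)C | intermediate
29 | tricyclic β-hydroxy ketone (C3–OH) | O=C1C[C@@H](O)[C@]2(C)[C@@H]3[C@@H]([C@H]2C(=O)C[C@H]3C)[C@@]1(C)CO[Si](c5ccccc5)(c5ccccc5)C(C)(C)C | intermediate
30 | C1 alcohol, C3 pent-4-enoate (1,3-anti) | O[C@@H]1C[C@@H](OC(=O)CCC=C)[C@]2(C)[C@@H]3[C@@H]([C@H]2C(=O)C[C@H]3C)[C@@]1(C)CO[Si](c5ccccc5)(c5ccccc5)C(C)(C)C | intermediate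
31 | angelic acid, (Z)-2-methylbut-2-enoic acid | C/C=C(/C)C(=O)O | starting material
32 | angelic 2,4,6-trichlorobenzoic mixed anhydride | C/C=C(/C)C(=O)OC(=O)c1c(Cl)cc(Cl)cc1Cl | intermediate
33 | C1 angelate, C3 pent-4-enoate, CH2OTBDPS | C/C=C(/C)C(=O)O[C@@H]1C[C@@H](OC(=O)CCC=C)[C@]2(C)[C@@H]3[C@@H]([C@H]2C(=O)C[C@H]3C)[C@@]1(C)CO[Si](c5ccccc5)(c5ccccc5)C(C)(C)C | intermediate
34 | C1 angelate, C3 pent-4-enoate, CH2OH | C/C=C(/C)C(=O)O[C@@H]1C[C@@H](OC(=O)CCC=C)[C@]2(C)[C@@H]3[C@@H]([C@H]2C(=O)C[C@H]3C)[C@@]1(C)CO | intermediate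
35 | C1 angelate, C3 pent-4-enoate, CH2OAc | C/C=C(/C)C(=O)O[C@@H]1C[C@@H](OC(=O)CCC=C)[C@]2(C)[C@@H]3[C@@H]([C@H]2C(=O)C[C@H]3C)[C@@]1(C)COC(C)=O | intermediate
36 | CNP0212099.1 | C/C=C(/C)C(=O)O[C@@H]1C[C@@H](O)[C@]2(C)[C@@H]3[C@@H]([C@H]2C(=O)C[C@H]3C)[C@@]1(C)COC(C)=O | target

---

**Step count**

Total: 24 steps. Longest linear sequence: 23 steps (steps 1–6 and 8–24; step 7 is the side branch).

**Steps most likely to fail**

Step 18 (key step). The tertiary cyclobutyl radical may be reduced before the slow 7‑endo closure (net hydrogenation of the methylene), the iron enolate may expel the 4‑methoxybenzyloxide, or the ring may close with the wrong facial course at C3. The fallback sets out from ynone 23. Hydroiodination (NaI, AcOH, rt) should give (Z)-β-iodo enone F1. A palladium‑catalysed reductive Heck cyclisation (Pd(OAc)2, PPh3, HCO2Na, Et4NCl, DMF, 80 °C) is then used: the alkenylpalladium adds 7‑exo to the methylene on the tether face, and the neopentyl palladium species, which has no β‑hydrogen, is reduced by formate to the C4 methyl, to give cycloheptenone F2. Copper‑catalysed conjugate borylation (B2pin2, CuCl, NaOtBu, xantphos, MeOH, THF) should place boron on the outer, pseudo‑equatorial side of C3 to give β-boryl ketone F3. Oxidation (NaBO3, THF/H2O) gives β‑hydroxy ketone 29, where the route is rejoined; no PMB ether is then needed.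

Step 8 (keteniminium [2+2]). The facial bias of the auxiliary may be poorly transferred to C6 if the alkene approaches with mixed cis/trans topicity, and the hindered neopentyl‑type alkene may react more slowly than the keteniminium decomposes. The fallback sets out from alkene 7. Reductive ozonolysis (O3, CH2Cl2, −78 °C; PPh3) gives quaternary aldehyde F4, and Ohira–Bestmann homologation (dimethyl (1-diazo-2-oxopropyl)phosphonate, K2CO3, MeOH) gives alkyne F5. Cycloaddition of keteniminium F9 (made by the methods of steps 7 and 8 from acid 8 and the enantiomer of trans‑2,5‑dimethylpyrrolidine appropriate for the drawn C5 configuration) with F5 gives cyclobuteniminium triflate F6, in which only C5 is created so that no topicity question arises, and hydrolysis gives cyclobutenone F7. Hydrogenation (H2, Pd/C, EtOAc) adds hydrogen anti to the C5 substituent and gives cis‑cyclobutanone 14, where the route is rejoined before the DBU equilibration to 15.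

Step 11 (Mukaiyama aldol). The strain of the bicyclo[3.1.1]heptanone may make the ring closure fail, through protodesilylation of the enol ether without C–C bond formation or retro‑aldol on work‑up. The fallback sets out from 17. Bromination of the silyl enol ether (NBS, THF, −78 °C) gives α-bromo cyclobutanone aldehyde F8. A samarium‑mediated intramolecular Reformatsky reaction (SmI2, THF, −78 °C) gives the chelated samarium aldolate, which should resist reversal, and on protonation hydroxy ketone 18, where the route is rejoined.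

**Further compounds**

F1 | step 18 | (Z)-β-iodo enone from ynone 23 | C=C2[C@@H]3[C@@H]([C@H]2C(=O)C[C@H]3C)[C@@](C)(CO[Si](c5ccccc5)(c5ccccc5)C(C)(C)C)C(=O)/C=C\I
F2 | step 18 | tricyclic cycloheptenone (C2=C3, C4 methyl) | O=C1C=C[C@]2(C)[C@@H]3[C@@H]([C@H]2C(=O)C[C@H]3C)[C@@]1(C)CO[Si](c5ccccc5)(c5ccccc5)C(C)(C)C
F3 | step 18 | β-boryl ketone (pinacol boronate on C3) | O=C1C[C@@H](B4OC(C)(C)C(C)(C)O4)[C@]2(C)[C@@H]3[C@@H]([C@H]2C(=O)C[C@H]3C)[C@@]1(C)CO[Si](c5ccccc5)(c5ccccc5)C(C)(C)C
F4 | step 8 | quaternary aldehyde from ozonolysis of 7 | O=C[C@@](C)(CO[Si](c1ccccc1)(c1ccccc1)C(C)(C)C)CO[Si](C)(C)C(C)(C)C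
F5 | step 8 | terminal alkyne analogue of 7 | C#C[C@@](C)(CO[Si](c1ccccc1)(c1ccccc1)C(C)(C)C)CO[Si](C)(C)C(C)(C)C
F6 | step 8 | cyclobuteniminium triflate | COC(=O)C[C@@H](C)[C@H]1C(=[N+]2C(C)CCC2C)C=C1[C@@](C)(CO[Si](c3ccccc3)(c3ccccc3)C(C)(C)C)CO[Si](C)(C)C(C)(C)C.[O-]S(=O)(=O)C(F)(F)F
F7 | step 8 | 3,4-disubstituted cyclobut-2-enone | COC(=O)C[C@@H](C)[C@H]1C(=O)C=C1[C@@](C)(CO[Si](c2ccccc2)(c2ccccc2)C(C)(C)C)CO[Si](C)(C)C(C)(C)C
F8 | step 11 | α-bromo cyclobutanone aldehyde (C7–Br, either epimer) | O=CC[C@@H](C)[C@@H]1C(=O)C(Br)[C@H]1[C@@](C)(CO[Si](c2ccccc2)(c2ccccc2)C(C)(C)C)CO[Si](C)(C)C(C)(C)C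
F9 | step 8 | keteniminium triflate from 8 and one enantiomer of trans-2,5-dimethylpyrrolidine (pyrrolidine stereochemistry not shown here or in F6) | COC(=O)C[C@@H](C)C=C=[N+]1C(C)CCC1C.[O-]S(=O)(=O)C(F)(F)F
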